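**Retrosynthetic overview**

Numbering is that of germacranolides: ring carbons C1–C10, lactone carbons C11 (α) and C12 (C=O), exocyclic C13, methyls C14 (on C10) and C15 (on C4).
1. Disconnections: the O8 side-chain ester (made last); the γ-lactone through the C7–C11 bond together with C11=C13 in one pot (key step); the ten-membered ring by ring-closing metathesis at C1=C10; the open chain by two catalytic enal alkynylations (C8–C9 and C6–C7).
2. Ring order: ring A (ten-membered carbocycle, step 11) first, then ring B (γ-lactone, step 13) is stitched onto the finished medium ring across C6–C7.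
3. Enabling feature: C7 lies between the two oxygen-bearing ring carbons C6 and C8, and in the target O6, C11, O8 and O9 all sit on one face of ring A (cis-fused lactone). A trans C7–C8 oxirane whose oxygen is anti to O6 therefore puts C7 in 5-exo-tet reach of a carbanion tethered to O6; its opening inverts C7 and sets free the C8 hydroxyl that later carries the side chain.
4. Stereocontrol: C9 and C6 by ligand-controlled alkynylation, C7/C8 by Sharpless epoxidation directed by the C9 hydroxyl, C7 inverted in the key step, the side-chain centre from (4R)-4-methyloxolan-2-one.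

Key step: step 13

Assumption 1: the zinc–ProPhenol alkynylations are taken to follow the sense "(R,R)-ligand gives Re-face addition to an enal"; should the opposite hold, the antipodal ligand is used in steps 1 and 6.
Assumption 2: (4R)-4-methyloxolan-2-one is taken as a purchasable building block.

**Route**

Step 1
Reactants: 1 2-methylprop-2-enal (methacrolein); 2 ethynyltrimethylsilane
Product: 3 (3R)-2-methyl-5-(trimethylsilyl)pent-1-en-4-yn-3-ol
Conditions: (S,S)-ProPhenol (10 mol %), Me2Zn (3 equiv), Ph3P=O (20 mol %), toluene, 0 °C; aq. NH4Cl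
Reagents that add atoms: none
Why: Zinc–ProPhenol catalysed enantioselective alkynylation of an enal (Trost alkynylation), in which the zinc alkynylide should add to the Si face of the aldehyde and so set the C9 carbinol.

Step 2
Reactants: 3 (3R)-2-methyl-5-(trimethylsilyl)pent-1-en-4-yn-3-ol
Product: 4 tert-butyldimethyl{[(3R)-2-methyl-5-(trimethylsilyl)pent-1-en-4-yn-3-yl]oxy}silane
Conditions: TBSCl, imidazole, DMF, 23 °C
Reagents that add atoms: tert-butyldimethylsilyl chloride, CC(C)(C)[Si](C)(C)Cl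
Why: Silyl ether formation on a secondary alcohol (silylation), which leaves the stereocentre untouched and masks O9 through the organometallic steps.

Step 3
Reactants: 4 tert-butyldimethyl{[(3R)-2-methyl-5-(trimethylsilyl)pent-1-en-4-yn-3-yl]oxy}silane
Product: 5 tert-butyldimethyl{[(3R)-2-methylpent-1-en-4-yn-3-yl]oxy}silane
Conditions: K2CO3 (cat.), MeOH, 0 → 23 °C
Reagents that add atoms: none
Why: Methoxide-mediated protodesilylation of the C(sp)–SiMe3 bond, which is far faster than cleavage of the hindered O–Si bond.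

Step 4
Reactants: 6 hex-1-en-5-yne
Product: 8 (2E)-3-methylhepta-2,6-dien-1-ol, via alkenyldimethylalane 7 (not isolated)
Conditions: Me3Al (2 equiv), Cp2ZrCl2 (25 mol %), CH2Cl2, 23 °C; then n-BuLi, THF, −78 °C; (CH2O)n, −78 → 23 °C
Reagents that add atoms: trimethylaluminium, C[Al](C)C; formaldehyde (from paraformaldehyde), C=O
Why: Negishi zirconium-catalysed carboalumination (syn methylalumination of the terminal alkyne, the isolated vinyl group being inert) followed by hydroxymethylation of the derived aluminate with retention, which sets the 4E olefin and C15.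

Step 5
Reactants: 8 (2E)-3-methylhepta-2,6-dien-1-ol
Product: 9 (2E)-3-methylhepta-2,6-dienal
Conditions: TEMPO (10 mol %), (diacetoxyiodo)benzene (1.1 equiv), CH2Cl2, 23 °C
Reagents that add atoms: none
Why: Oxoammonium (TEMPO) oxidation of a primary allylic alcohol to the enal, mild enough not to isomerize the 2E olefin.

Step 6
Reactants: 5 tert-butyldimethyl{[(3R)-2-methylpent-1-en-4-yn-3-yl]oxy}silane; 9 (2E)-3-methylhepta-2,6-dienal
Product: 10 (3R,6S,7E)-3-[(tert-butyldimethylsilyl)oxy]-2,8-dimethyldodeca-1,7,11-trien-4-yn-6-ol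
Conditions: (R,R)-ProPhenol (20 mol %), Me2Zn, Ph3P=O (40 mol %), toluene, 0 → 4 °C; aq. NH4Cl
Reagents that add atoms: none
Why: Second zinc–ProPhenol enal alkynylation, which forms C6–C7 and should set the C6 carbinol by ligand-controlled Re-face addition, the remote C9 centre having little influence.

Step 7
Reactants: 10 (3R,6S,7E)-3-[(tert-butyldimethylsilyl)oxy]-2,8-dimethyldodeca-1,7,11-trien-4-yn-6-ol
Product: 11 (3S,4E,6R,7E)-3-[(tert-butyldimethylsilyl)oxy]-2,8-dimethyldodeca-1,4,7,11-tetraen-6-ol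
Conditions: NaAlH2(OCH2CH2OCH3)2 (Red-Al), THF, −20 → 0 °C; Rochelle salt
Reagents that add atoms: none
Why: Hydroxyl-directed trans-hydroalumination of the propargylic alcohol (Red-Al reduction), which should give only the E C7=C8 olefin; the descriptors change by CIP priority only.

Step 8
Reactants: 11 (3S,4E,6R,7E)-3-[(tert-butyldimethylsilyl)oxy]-2,8-dimethyldodeca-1,4,7,11-tetraen-6-ol; 12 2-(diethoxyphosphoryl)acetic acid
Product: 13 (3S,4E,6R,7E)-3-[(tert-butyldimethylsilyl)oxy]-2,8-dimethyldodeca-1,4,7,11-tetraen-6-yl 2-(diethoxyphosphoryl)acetate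
Conditions: DCC, DMAP (10 mol %), CH2Cl2, 0 → 23 °C
Reagents that add atoms: none
Why: Steglich esterification with retention at C6; the phosphonoacetate blocks O6 during the epoxidation and is the C11–C12 unit of the lactone.

Step 9
Reactants: 13 (3S,4E,6R,7E)-3-[(tert-butyldimethylsilyl)oxy]-2,8-dimethyldodeca-1,4,7,11-tetraen-6-yl 2-(diethoxyphosphoryl)acetate
Product: 14 (3S,4E,6R,7E)-3-hydroxy-2,8-dimethyldodeca-1,4,7,11-tetraen-6-yl 2-(diethoxyphosphoryl)acetate
Conditions: HF·pyridine, pyridine, THF, 0 → 23 °C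
Reagents that add atoms: none
Why: Buffered fluoride desilylation frees the C9 hydroxyl that must direct the epoxidation, without ionizing the doubly allylic carbinol.

Step 10
Reactants: 14 (3S,4E,6R,7E)-3-hydroxy-2,8-dimethyldodeca-1,4,7,11-tetraen-6-yl 2-(diethoxyphosphoryl)acetate
Product: 15 (1S,2E)-1-{(2R,3R)-3-[(1R)-1-hydroxy-2-methylprop-2-en-1-yl]oxiran-2-yl}-3-methylhepta-2,6-dien-1-yl 2-(diethoxyphosphoryl)acetate
Conditions: Ti(OiPr)4 (20 mol %), D-(−)-diisopropyl tartrate (24 mol %), t-BuOOH, 4 Å MS, CH2Cl2, −20 °C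
Reagents that add atoms: tert-butyl hydroperoxide, CC(C)(C)OO
Why: Sharpless asymmetric epoxidation in the matched (kinetic-resolution) sense: D-(−)-DIPT should deliver oxygen to the face of the E C7=C8 olefin that gives the erythro epoxy alcohol (7R,8R), while the isopropenyl group is mismatched for this C9 configuration and C4=C5 is not allylic to a free hydroxyl.

Step 11
Reactants: 15 (1S,2E)-1-{(2R,3R)-3-[(1R)-1-hydroxy-2-methylprop-2-en-1-yl]oxiran-2-yl}-3-methylhepta-2,6-dien-1-yl 2-(diethoxyphosphoryl)acetate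
Product: 16 (1R,2S,3E,7Z,9R,10R)-9-hydroxy-4,8-dimethyl-11-oxabicyclo[8.1.0]undeca-3,7-dien-2-yl 2-(diethoxyphosphoryl)acetate
Conditions: second-generation Hoveyda–Grubbs catalyst, RuCl2(H2IMes)(=CH–C6H4-2-OiPr) (10 mol %), 1,4-benzoquinone (20 mol %), toluene (1 mM), 80 °C
Reagents that add atoms: none
Why: Ring-closing metathesis of the vinyl and isopropenyl termini, in which a ten-membered ring should close with the ring carbons cis on the new trisubstituted olefin (1(10)Z), the free allylic hydroxyl assists loading and the trans-oxirane rules out the six-membered closure onto C4=C5.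

Step 12
Reactants: 16 (1R,2S,3E,7Z,9R,10R)-9-hydroxy-4,8-dimethyl-11-oxabicyclo[8.1.0]undeca-3,7-dien-2-yl 2-(diethoxyphosphoryl)acetate
Product: 17 (1R,2S,3E,7Z,9R,10S)-9-[(tert-butyldimethylsilyl)oxy]-4,8-dimethyl-11-oxabicyclo[8.1.0]undeca-3,7-dien-2-yl 2-(diethoxyphosphoryl)acetate
Conditions: TBSOTf, 2,6-lutidine, CH2Cl2, −78 °C
Reagents that add atoms: tert-butyldimethylsilyl trifluoromethanesulfonate, CC(C)(C)[Si](C)(C)OS(=O)(=O)C(F)(F)F
Why: Silylation of the hindered C9 alcohol with a silyl triflate, so that no alkoxide next to the oxirane (Payne shift) can form in step 13 and O9 stays distinct from O8.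

Step 13
Reactants: 17 (1R,2S,3E,7Z,9R,10S)-9-[(tert-butyldimethylsilyl)oxy]-4,8-dimethyl-11-oxabicyclo[8.1.0]undeca-3,7-dien-2-yl 2-(diethoxyphosphoryl)acetate
Product: 19 (3aR,4S,5R,6Z,10E,11aS)-5-[(tert-butyldimethylsilyl)oxy]-4-hydroxy-6,10-dimethyl-3-methylidene-3a,4,5,8,9,11a-hexahydrocyclodeca[b]furan-2(3H)-one, via α-phosphono lactone 18 (not isolated)
Conditions: NaH (1.1 equiv), THF, 0 → 45 °C; then (CH2O)n, 45 °C
Reagents that add atoms: formaldehyde (from paraformaldehyde), C=O
Why: Deprotonation of the phosphonoacetate gives a stabilized carbanion that opens the oxirane at C7 by SN2 attack, the C8 alkoxide is quenched at once by the more acidic C11–H of the α-phosphono lactone, and the phosphonate carbanion so formed olefinates formaldehyde (Horner–Wadsworth–Emmons) to the exocyclic methylene. The closest known reaction types are the cyclization of ester-tethered stabilized carbanions onto epoxides to give γ-lactones and the methylenation of α-diethoxyphosphoryl lactones with formaldehyde. The γ-lactone closes in the 5-exo-tet mode onto the preformed ten-membered ring, and the three-atom tether on O6 can reach only the face of C7 syn to O6, which gives the cis ring fusion. C7 is set by inversion at the oxirane carbon fixed in step 10 and C8 keeps its oxygen with retention, so that O6, C11, O8 and O9 end up on one face of ring A. The step needs attack at C7 and not at C8 (6-endo) and C- over O-alkylation; the tether length, the anti arrangement of O6 and the oxirane oxygen that goes with a gauche C5–C6–C7–C8 ring torsion, and the soft carbanion should secure this. With one equivalent of base only the weakly basic phosphate remains at the end, so the free C8 hydroxyl should neither take over the silyl group from O9 nor translactonize.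

Step 14
Reactants: 20 (4R)-4-methyloxolan-2-one
Product: 22 benzyl (3R)-4-hydroxy-3-methylbutanoate, via potassium hydroxy carboxylate 21 (not isolated)
Conditions: KOH (1.0 equiv), MeOH/H2O, 23 °C; evaporate; BnBr, DMF, 23 °C
Reagents that add atoms: potassium hydroxide, [K+].[OH-]; benzyl bromide, BrCc1ccccc1
Why: Saponification of the γ-lactone followed by SN2 O-alkylation of the carboxylate, as used for 4-hydroxybutanoates; the stereocentre is not involved and the product is used at once.

Step 15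
Reactants: 22 benzyl (3R)-4-hydroxy-3-methylbutanoate; 23 octadecanoyl chloride
Product: 24 benzyl (3R)-3-methyl-4-(octadecanoyloxy)butanoate
Conditions: pyridine, DMAP (cat.), CH2Cl2, 0 → 23 °C
Reagents that add atoms: none
Why: Acylation of the primary alcohol by an acid chloride under nucleophilic catalysis, which should outrun relactonization.

Step 16
Reactants: 24 benzyl (3R)-3-methyl-4-(octadecanoyloxy)butanoate
Product: 25 (3R)-3-methyl-4-(octadecanoyloxy)butanoic acid
Conditions: H2 (1 atm), palladium on carbon (Pd/C, 10 wt %), EtOAc, 23 °C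
Reagents that add atoms: none
Why: Hydrogenolysis of the benzyl ester, selective because the fragment holds no olefin and the alkyl ester is inert.

Step 17
Reactants: 19 (3aR,4S,5R,6Z,10E,11aS)-5-[(tert-butyldimethylsilyl)oxy]-4-hydroxy-6,10-dimethyl-3-methylidene-3a,4,5,8,9,11a-hexahydrocyclodeca[b]furan-2(3H)-one; 25 (3R)-3-methyl-4-(octadecanoyloxy)butanoic acid
Product: 26 (3aS,4S,5R,6Z,10E,11aS)-5-[(tert-butyldimethylsilyl)oxy]-6,10-dimethyl-3-methylidene-2-oxo-2,3,3a,4,5,8,9,11a-octahydrocyclodeca[b]furan-4-yl (3R)-3-methyl-4-(octadecanoyloxy)butanoate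
Conditions: DCC, DMAP, CH2Cl2, 0 → 23 °C
Reagents that add atoms: none
Why: Steglich esterification of the only free hydroxyl (O8) with retention at C8; the descriptor at C7 changes by CIP priority only.

Step 18
Reactants: 26 (3aS,4S,5R,6Z,10E,11aS)-5-[(tert-butyldimethylsilyl)oxy]-6,10-dimethyl-3-methylidene-2-oxo-2,3,3a,4,5,8,9,11a-octahydrocyclodeca[b]furan-4-yl (3R)-3-methyl-4-(octadecanoyloxy)butanoate
Product: 27 (3aS,4S,5R,6Z,10E,11aS)-5-hydroxy-6,10-dimethyl-3-methylidene-2-oxo-2,3,3a,4,5,8,9,11a-octahydrocyclodeca[b]furan-4-yl (3R)-3-methyl-4-(octadecanoyloxy)butanoate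
Conditions: HF·pyridine, pyridine, THF, 0 → 23 °C
Reagents that add atoms: none
Why: Buffered fluoride desilylation, mild enough to leave the α-methylene lactone and both esters intact and not to drive an O8 to O9 acyl shift.

**Compound list**

1 | 2-methylprop-2-enal (methacrolein) | C=C(C)C=O | starting material
2 | ethynyltrimethylsilane | C#C[Si](C)(C)C | starting material
3 | (3R)-2-methyl-5-(trimethylsilyl)pent-1-en-4-yn-3-ol | C[Si](C)(C)C#C[C@H](O)C(C)=C | intermediate
4 | tert-butyldimethyl{[(3R)-2-methyl-5-(trimethylsilyl)pent-1-en-4-yn-3-yl]oxy}silane | C[Si](C)(C)C#C[C@H](O[Si](C)(C)C(C)(C)C)C(C)=C | intermediate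
5 | tert-butyldimethyl{[(3R)-2-methylpent-1-en-4-yn-3-yl]oxy}silane | C#C[C@H](O[Si](C)(C)C(C)(C)C)C(C)=C | intermediate
6 | hex-1-en-5-yne | C=CCCC#C | starting material
7 | dimethyl[(1E)-2-methylhexa-1,5-dien-1-yl]alane | C=CCC/C(C)=C/[Al](C)C | intermediate
8 | (2E)-3-methylhepta-2,6-dien-1-ol | C=CCC/C(C)=C/CO | intermediate
9 | (2E)-3-methylhepta-2,6-dienal | C=CCC/C(C)=C/C=O | intermediate
10 | (3R,6S,7E)-3-[(tert-butyldimethylsilyl)oxy]-2,8-dimethyldodeca-1,7,11-trien-4-yn-6-ol | C=CCC/C(C)=C/[C@H](O)C#C[C@H](O[Si](C)(C)C(C)(C)C)C(C)=C | intermediate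
11 | (3S,4E,6R,7E)-3-[(tert-butyldimethylsilyl)oxy]-2,8-dimethyldodeca-1,4,7,11-tetraen-6-ol | C=CCC/C(C)=C/[C@H](O)/C=C/[C@H](O[Si](C)(C)C(C)(C)C)C(C)=C | intermediate
12 | 2-(diethoxyphosphoryl)acetic acid | OC(=O)CP(=O)(OCC)OCC | starting material
13 | (3S,4E,6R,7E)-3-[(tert-butyldimethylsilyl)oxy]-2,8-dimethyldodeca-1,4,7,11-tetraen-6-yl 2-(diethoxyphosphoryl)acetate | C=CCC/C(C)=C/[C@H](OC(=O)CP(=O)(OCC)OCC)/C=C/[C@H](O[Si](C)(C)C(C)(C)C)C(C)=C | intermediate
14 | (3S,4E,6R,7E)-3-hydroxy-2,8-dimethyldodeca-1,4,7,11-tetraen-6-yl 2-(diethoxyphosphoryl)acetate | C=CCC/C(C)=C/[C@H](OC(=O)CP(=O)(OCC)OCC)/C=C/[C@H](O)C(C)=C | intermediate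
15 | (1S,2E)-1-{(2R,3R)-3-[(1R)-1-hydroxy-2-methylprop-2-en-1-yl]oxiran-2-yl}-3-methylhepta-2,6-dien-1-yl 2-(diethoxyphosphoryl)acetate | C=CCC/C(C)=C/[C@H](OC(=O)CP(=O)(OCC)OCC)[C@H]1O[C@@H]1[C@H](O)C(C)=C | intermediate
16 | (1R,2S,3E,7Z,9R,10R)-9-hydroxy-4,8-dimethyl-11-oxabicyclo[8.1.0]undeca-3,7-dien-2-yl 2-(diethoxyphosphoryl)acetate | CCOP(=O)(CC(=O)O[C@H]1/C=C(\C)CC/C=C(/C)[C@@H](O)[C@H]2O[C@@H]21)OCC | intermediate
17 | (1R,2S,3E,7Z,9R,10S)-9-[(tert-butyldimethylsilyl)oxy]-4,8-dimethyl-11-oxabicyclo[8.1.0]undeca-3,7-dien-2-yl 2-(diethoxyphosphoryl)acetate | CCOP(=O)(CC(=O)O[C@H]1/C=C(\C)CC/C=C(/C)[C@@H](O[Si](C)(C)C(C)(C)C)[C@H]2O[C@@H]21)OCC | intermediate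
18 | diethyl [(3aR,4S,5R,6Z,10E,11aS)-5-[(tert-butyldimethylsilyl)oxy]-4-hydroxy-6,10-dimethyl-2-oxo-2,3,3a,4,5,8,9,11a-octahydrocyclodeca[b]furan-3-yl]phosphonate (C3 epimers) | CCOP(=O)(OCC)C1C(=O)O[C@H]2/C=C(\C)CC/C=C(/C)[C@@H](O[Si](C)(C)C(C)(C)C)[C@@H](O)[C@@H]12 | intermediate
19 | (3aR,4S,5R,6Z,10E,11aS)-5-[(tert-butyldimethylsilyl)oxy]-4-hydroxy-6,10-dimethyl-3-methylidene-3a,4,5,8,9,11a-hexahydrocyclodeca[b]furan-2(3H)-one | C=C1C(=O)O[C@H]2/C=C(\C)CC/C=C(/C)[C@@H](O[Si](C)(C)C(C)(C)C)[C@@H](O)[C@@H]12 | intermediate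
20 | (4R)-4-methyloxolan-2-one | C[C@H]1COC(=O)C1 | starting material
21 | potassium (3R)-4-hydroxy-3-methylbutanoate | [K+].[O-]C(=O)C[C@@H](C)CO | intermediate
22 | benzyl (3R)-4-hydroxy-3-methylbutanoate | O=C(C[C@@H](C)CO)OCc1ccccc1 | intermediate
23 | octadecanoyl chloride | CCCCCCCCCCCCCCCCCC(=O)Cl | starting material
24 | benzyl (3R)-3-methyl-4-(octadecanoyloxy)butanoate | CCCCCCCCCCCCCCCCCC(=O)OC[C@H](C)CC(=O)OCc1ccccc1 | intermediate
25 | (3R)-3-methyl-4-(octadecanoyloxy)butanoic acid | CCCCCCCCCCCCCCCCCC(=O)OC[C@H](C)CC(=O)O | intermediate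
26 | (3aS,4S,5R,6Z,10E,11aS)-5-[(tert-butyldimethylsilyl)oxy]-6,10-dimethyl-3-methylidene-2-oxo-2,3,3a,4,5,8,9,11a-octahydrocyclodeca[b]furan-4-yl (3R)-3-methyl-4-(octadecanoyloxy)butanoate | C=C1C(=O)O[C@H]2/C=C(\C)CC/C=C(/C)[C@@H](O[Si](C)(C)C(C)(C)C)[C@@H](OC(=O)C[C@@H](C)COC(=O)CCCCCCCCCCCCCCCCC)[C@@H]12 | intermediate
27 | (3aS,4S,5R,6Z,10E,11aS)-5-hydroxy-6,10-dimethyl-3-methylidene-2-oxo-2,3,3a,4,5,8,9,11a-octahydrocyclodeca[b]furan-4-yl (3R)-3-methyl-4-(octadecanoyloxy)butanoate | C=C1C(=O)O[C@H]2/C=C(\C)CC/C=C(/C)[C@@H](O)[C@@H](OC(=O)C[C@@H](C)COC(=O)CCCCCCCCCCCCCCCCC)[C@@H]12 | target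

**Step count**

Total steps: 18. Longest linear sequence: 13 steps (1–3, 6–13, 17, 18).

**Steps most likely to fail**

Step 11 (ring-closing metathesis). The open chain is not pre-organized, so intermolecular metathesis, closure to the 1(10)E olefin or ruthenium-hydride isomerization of the allylic alcohol may win. The fallback reverses the ring order and uses the lactone as a template. It sets out from 15: silylation (TBSOTf, 2,6-lutidine) gives the open-chain silyl ether (1S,2E)-1-{(2R,3S)-3-[(1R)-1-[(tert-butyldimethylsilyl)oxy]-2-methylprop-2-en-1-yl]oxiran-2-yl}-3-methylhepta-2,6-dien-1-yl 2-(diethoxyphosphoryl)acetate F1. NaH in THF then closes the γ-lactone on the open chain by the same 5-exo-tet oxirane opening and gives the open-chain α-phosphono lactone diethyl {(4R,5S)-4-[(1S,2R)-2-[(tert-butyldimethylsilyl)oxy]-1-hydroxy-3-methylbut-3-en-1-yl]-5-[(1E)-2-methylhexa-1,5-dien-1-yl]-2-oxooxolan-3-yl}phosphonate F2, whose cis-disubstituted lactone holds both olefin-bearing arms on one face. Ring-closing metathesis of F2 with the same catalyst should give 18, here isolated, and NaH with paraformaldehyde converts 18 into 19, where the route is rejoined.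

Step 13 (key step). C-alkylation at C7 may be slow in the medium ring, so that base-driven processes take over: isomerization of the oxirane to an allylic alcohol, silyl shift from O9 to the transient C8 alkoxide, or lactone migration to O8. The fallback replaces the carbanion by neutral nucleophilic catalysis. It sets out from 17: methanolysis (K2CO3, MeOH, 0 °C) removes the phosphonoacetate and gives the epoxy alcohol (1R,2S,3E,7Z,9R,10S)-9-[(tert-butyldimethylsilyl)oxy]-4,8-dimethyl-11-oxabicyclo[8.1.0]undeca-3,7-dien-2-ol F3. Acryloyl chloride and i-Pr2NEt give the acrylate (1R,2S,3E,7Z,9R,10S)-9-[(tert-butyldimethylsilyl)oxy]-4,8-dimethyl-11-oxabicyclo[8.1.0]undeca-3,7-dien-2-yl prop-2-enoate F4. PMe3 (20 mol %) in tert-butanol should then effect a Morita–Baylis–Hillman-type cycloisomerization, by analogy with enone-tethered epoxides: the phosphine adds to the acrylate, the zwitterionic enolate opens the oxirane at C7 in the same 5-exo-tet sense, the alkoxide is protonated by the solvent, and loss of PMe3 unveils the methylene. This gives 19 directly.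

Step 17 (esterification of the C8 hydroxyl). Acylation of this hindered hydroxyl may be slow, which gives time for conjugate addition of DMAP to the exocyclic methylene, N-acylurea formation or lactone migration from O6 to O8. The fallback acylates before the methylene exists. It sets out from 17: step 13 is stopped before formaldehyde is added (aq. NH4Cl), which gives 18 in isolated form. Esterification of 18 with 25 (DCC, DMAP) gives (3aS,4S,5R,6Z,10E,11aS)-5-[(tert-butyldimethylsilyl)oxy]-3-(diethoxyphosphoryl)-6,10-dimethyl-2-oxo-2,3,3a,4,5,8,9,11a-octahydrocyclodeca[b]furan-4-yl (3R)-3-methyl-4-(octadecanoyloxy)butanoate F5. Horner–Wadsworth–Emmons methylenation of F5 (K2CO3, aqueous formaldehyde, THF, 0 °C) gives 26, where the route is rejoined.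

**Further compounds**

F1 | step 11 | (1S,2E)-1-{(2R,3S)-3-[(1R)-1-[(tert-butyldimethylsilyl)oxy]-2-methylprop-2-en-1-yl]oxiran-2-yl}-3-methylhepta-2,6-dien-1-yl 2-(diethoxyphosphoryl)acetate | C=CCC/C(C)=C/[C@H](OC(=O)CP(=O)(OCC)OCC)[C@H]1O[C@@H]1[C@H](O[Si](C)(C)C(C)(C)C)C(C)=C
F2 | step 11 | diethyl {(4R,5S)-4-[(1S,2R)-2-[(tert-butyldimethylsilyl)oxy]-1-hydroxy-3-methylbut-3-en-1-yl]-5-[(1E)-2-methylhexa-1,5-dien-1-yl]-2-oxooxolan-3-yl}phosphonate (C3 epimers) | CCOP(=O)(OCC)C1C(=O)O[C@@H](/C=C(\C)CCC=C)[C@H]1[C@H](O)[C@H](O[Si](C)(C)C(C)(C)C)C(C)=C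
F3 | step 13 | (1R,2S,3E,7Z,9R,10S)-9-[(tert-butyldimethylsilyl)oxy]-4,8-dimethyl-11-oxabicyclo[8.1.0]undeca-3,7-dien-2-ol | O[C@H]1/C=C(\C)CC/C=C(/C)[C@@H](O[Si](C)(C)C(C)(C)C)[C@H]2O[C@@H]21
F4 | step 13 | (1R,2S,3E,7Z,9R,10S)-9-[(tert-butyldimethylsilyl)oxy]-4,8-dimethyl-11-oxabicyclo[8.1.0]undeca-3,7-dien-2-yl prop-2-enoate | C=CC(=O)O[C@H]1/C=C(\C)CC/C=C(/C)[C@@H](O[Si](C)(C)C(C)(C)C)[C@H]2O[C@@H]21
F5 | step 17 | (3aS,4S,5R,6Z,10E,11aS)-5-[(tert-butyldimethylsilyl)oxy]-3-(diethoxyphosphoryl)-6,10-dimethyl-2-oxo-2,3,3a,4,5,8,9,11a-octahydrocyclodeca[b]furan-4-yl (3R)-3-methyl-4-(octadecanoyloxy)butanoate (C3 epimers) | CCOP(=O)(OCC)C1C(=O)O[C@H]2/C=C(\C)CC/C=C(/C)[C@@H](O[Si](C)(C)C(C)(C)C)[C@@H](OC(=O)C[C@@H](C)COC(=O)CCCCCCCCCCCCCCCCC)[C@@H]12
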